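Labels: ring A (oxane) = O1, C8(=C9H2), C7(OH), C10H2, C11HBr, C12(CH3)2. Ring B (cyclohexane) = C1H (bonded to C7), C2H2, C3H2, C4(Cl)CH3, C5HBr, C6H2.
Retrosynthetic cuts, in order: C8=C9 (lactone methylenation); a helper C2=O; C3–C4 together with C5–Br (ring B); O1–C12 together with C11–Br (ring A); C1–C2 (epoxide opening); C7–C10 and the C6–alkyne bond (two copper couplings).
Enabling feature: in ring B the quaternary C4(Cl)(CH3) stands next to C5HBr, with Br, Cl and the C7 side chain all equatorial and CH3 axial. This is the imprint of an anti addition of Br+ and a carbon nucleophile (C3) across an (E)-2-chlorobut-2-enyl chain folded as a chair. BrCl addition to a cyclohexene would favour the diaxial mode instead.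
Forward order: the open chain is built from four small pieces, ring A closes by bromolactonisation, ring B closes by a bromonium-induced chloroalkene/silylalkyne cyclisation, then C2 deoxygenation, methylenation and desilylation.
Stereochemistry: C7 and C1 come from Sharpless epoxidation plus invertive alkynylation. C11 comes from a chiral bromolactonisation catalyst. C4 and C5 come from the E olefin geometry (relative) and from C1 through the chair (absolute).

Key step: step 8

Assumption: (E)-1,3-dichlorobut-2-ene is bought as the single E isomer (it can also be obtained by fractional distillation of the commercial E/Z mixture). The antipode of the organocatalyst in step 7 is the one that gives 11R.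

Step 1
Reactants: 1 prop-2-yn-1-ol; 2 (E)-1,3-dichlorobut-2-ene
Product: 3 (5E)-6-chlorohept-5-en-2-yn-1-ol
Conditions: CuI (10 mol %), NaI (10 mol %), K2CO3, DMF, rt
Reagents that add atoms: none
Why: Copper-catalysed SN2 coupling of a terminal alkyne with a primary allylic chloride (skipped-enyne synthesis) should leave the vinylic C–Cl bond and its E geometry untouched.

Step 2
Reactants: 3 (5E)-6-chlorohept-5-en-2-yn-1-ol; 4 1-bromo-3-methylbut-2-ene (prenyl bromide)
Product: 6 (2Z,5E)-6-chloro-2-(3-methylbut-2-en-1-yl)hepta-2,5-dien-1-ol, via alkenylmagnesium alkoxide 5 (not isolated)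
Conditions: iBuMgCl (2.3 equiv), Cp2TiCl2 (5 mol %), Et2O, 0 °C to rt; then CuI (10 mol %), 4, THF, 0 °C; H2O quench
Reagents that add atoms: none
Why: Titanocene-catalysed hydromagnesiation of a 2-alkyn-1-ol is a syn H–Mg addition that places magnesium next to the carbinol carbon, and the copper-catalysed allylation of 5 goes with retention, so the 2Z olefin (CH2OH cis to the chlorobutenyl chain) should result.

Step 3
Reactants: 6 (2Z,5E)-6-chloro-2-(3-methylbut-2-en-1-yl)hepta-2,5-dien-1-ol
Product: 7 [(2S,3R)-3-[(2E)-3-chlorobut-2-en-1-yl]-2-(3-methylbut-2-en-1-yl)oxiran-2-yl]methanol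
Conditions: Ti(OiPr)4 (10 mol %), L-(+)-diisopropyl tartrate (12 mol %), t-BuOOH, 4 Å MS, CH2Cl2, −20 °C
Reagents that add atoms: tert-butyl hydroperoxide, CC(C)(C)OO
Why: Sharpless asymmetric epoxidation touches only the allylic-alcohol olefin, and the L-(+)-tartrate catalyst delivers oxygen to the face that sets C7 and C1 as the (2S,3R) epoxide.

Step 4
Reactants: 7 [(2S,3R)-3-[(2E)-3-chlorobut-2-en-1-yl]-2-(3-methylbut-2-en-1-yl)oxiran-2-yl]methanol; 8 ethynyltrimethylsilane
Product: 10 (2R,3R,5E)-6-chloro-2-(3-methylbut-2-en-1-yl)-3-[(trimethylsilyl)ethynyl]hept-5-ene-1,2-diol, via alkynylalane 9 (not isolated)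
Conditions: 8, n-BuLi, toluene, 0 °C; Et2AlCl; then 7, 0 °C to rt; H2O quench
Reagents that add atoms: none
Why: Alkynylalane opening of a 2,3-epoxy alcohol is steered by the aluminium alkoxide to the distal and less hindered epoxide carbon (C1) and goes with inversion, which sets C1 against the retained C7–O stereocentre.

Step 5
Reactants: 10 (2R,3R,5E)-6-chloro-2-(3-methylbut-2-en-1-yl)-3-[(trimethylsilyl)ethynyl]hept-5-ene-1,2-diol
Product: 12 (2R,3R,5E)-6-chloro-2-hydroxy-2-(3-methylbut-2-en-1-yl)-3-[(trimethylsilyl)ethynyl]hept-5-enoic acid, via hydroxy aldehyde 11 (not isolated)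
Conditions: TEMPO (20 mol %), PhI(OAc)2 (2.2 equiv), MeCN/H2O 1:1, rt
Reagents that add atoms: water, O
Why: The TEMPO/PhI(OAc)2 oxidation takes the primary alcohol through 11 and its hydrate to the acid and cannot oxidise the tertiary alcohol, the olefins or the silylalkyne.

Step 6
Reactants: 12 (2R,3R,5E)-6-chloro-2-hydroxy-2-(3-methylbut-2-en-1-yl)-3-[(trimethylsilyl)ethynyl]hept-5-enoic acid
Product: 14 (2R,3R,5E)-6-chloro-2-(3-methylbut-2-en-1-yl)-2-[(triethylsilyl)oxy]-3-[(trimethylsilyl)ethynyl]hept-5-enoic acid, via bis-silylated acid 13 (not isolated)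
Conditions: Et3SiOTf (2.5 equiv), 2,6-lutidine, CH2Cl2, −78 to 0 °C; then THF/H2O, rt
Reagents that add atoms: triethylsilyl trifluoromethanesulfonate, CC[Si](CC)(CC)OS(=O)(=O)C(F)(F)F
Why: Silyl triflate/lutidine silylation is the standard way to cap a hindered tertiary alcohol, and water should hydrolyse only the labile silyl ester of 13.

Step 7
Reactants: 14 (2R,3R,5E)-6-chloro-2-(3-methylbut-2-en-1-yl)-2-[(triethylsilyl)oxy]-3-[(trimethylsilyl)ethynyl]hept-5-enoic acid
Product: 15 (3R,5R)-5-bromo-3-[(3R,5E)-6-chloro-1-(trimethylsilyl)hept-5-en-1-yn-3-yl]-6,6-dimethyl-3-[(triethylsilyl)oxy]oxan-2-one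
Conditions: 2,4,4,6-tetrabromocyclohexa-2,5-dienone (TBCO, 1.05 equiv), BINOL-derived amidine bifunctional organocatalyst (10 mol %), toluene/CH2Cl2, −50 °C
Reagents that add atoms: 2,4,4,6-tetrabromocyclohexa-2,5-dienone, BrC1=CC(Br)(Br)C=C(Br)C1=O
Why: In this catalytic asymmetric bromolactonisation Br+ goes to the most electron-rich (prenyl) olefin, the carboxyl group opens the bromonium ion anti at the tertiary carbon (6-endo, Markovnikov) to close ring A, and the chiral catalyst selects the olefin face that gives 11R.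

Step 8
Reactants: 15 (3R,5R)-5-bromo-3-[(3R,5E)-6-chloro-1-(trimethylsilyl)hept-5-en-1-yn-3-yl]-6,6-dimethyl-3-[(triethylsilyl)oxy]oxan-2-one
Product: 18 (3R,5R)-5-bromo-3-[(1S,4S,5S)-5-bromo-4-chloro-4-methyl-2-oxocyclohexyl]-6,6-dimethyl-3-[(triethylsilyl)oxy]oxan-2-one, via dioxacarbenium ion 16 (not isolated), via alpha-silyl ketone 17 (not isolated)
Conditions: Et2SBr·SbCl5Br (BDSB, 1.1 equiv), MeNO2, −25 °C, short contact; then H2O/MeCN, 0 °C
Reagents that add atoms: bromodiethylsulfonium bromopentachloroantimonate, CC[S+](Br)CC.Cl[Sb-](Cl)(Cl)(Cl)(Cl)Br; water, O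
Why: Proposed new method: Br+ from BDSB adds to the (E)-chloroalkene of 15 to give an unsymmetrical bromonium ion with its positive charge on C4 (stabilised by Cl and CH3), the silicon-bearing alkyne carbon C3 opens it anti to bromine, the β-silyl cyclohexenyl cation at C2 is trapped by the lactone carbonyl oxygen as 16, and water then restores the lactone, frees the C2 enol and protodesilylates 17 to 18. The closest known reaction types are the bromonium-induced polyene cyclisation with this reagent and the silylalkyne-terminated cation–olefin cyclisation that ends in a six-membered ketone, and chloroalkenes are known partners in cationic ring closures; what is new is that the chloroalkene is the olefin that takes up the halonium ion, so that chlorine stays on the new quaternary carbon. Ring B closes 6-endo at both π systems (6-endo-trig at C4=C5, 6-endo-dig at C2≡C3, the latter enforced by the β-silicon effect), and the temporary five-membered ring of 16 closes by oxygen capture of the vinyl cation, exo to C2=C3. C5 is set against C4 by the stereospecific anti addition across the E olefin (Br and Cl trans-diequatorial, CH3 axial), and both follow C1 because the chair-like fold keeps the large C7 substituent equatorial, which places Br cis to it. The step needs Br+ to choose the chloroalkene and carbon to beat oxygen as nucleophile: bridging electrophiles such as Br+ add to alkynes orders of magnitude more slowly than to alkenes whereas carbocations hardly make that difference, the only electron-rich olefin was used up in step 7, the C7 oxygen is a crowded tertiary silyl ether, and the carbonyl oxygen could reach the bromonium ion only through a seven-membered ring at C4 or an anti-Markovnikov opening at C5.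

Step 9
Reactants: 18 (3R,5R)-5-bromo-3-[(1S,4S,5S)-5-bromo-4-chloro-4-methyl-2-oxocyclohexyl]-6,6-dimethyl-3-[(triethylsilyl)oxy]oxan-2-one
Product: 20 (3R,5R)-5-bromo-3-[(1S,3S,4S)-3-bromo-4-chloro-4-methylcyclohexyl]-6,6-dimethyl-3-[(triethylsilyl)oxy]oxan-2-one, via tosylhydrazone 19 (not isolated)
Conditions: TsNHNH2, THF, rt to 40 °C; solvent switch to CHCl3, catecholborane, −10 °C; NaOAc·3H2O, reflux
Reagents that add atoms: none
Why: In this Caglioti-type deoxygenation, hydroboration of the C=N bond of 19 followed by acetate-induced loss of sulfinate and N2 replaces C=O by CH2 under near-neutral conditions that should spare the C–Br and C–Cl bonds and the lactone, and C1 stays in its favoured equatorial arrangement.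

Step 10
Reactants: 20 (3R,5R)-5-bromo-3-[(1S,3S,4S)-3-bromo-4-chloro-4-methylcyclohexyl]-6,6-dimethyl-3-[(triethylsilyl)oxy]oxan-2-one
Product: 21 {[(3R,5R)-5-bromo-3-[(1S,3S,4S)-3-bromo-4-chloro-4-methylcyclohexyl]-6,6-dimethyl-2-methylideneoxan-3-yl]oxy}triethylsilane
Conditions: Cp2TiMe2 (3 equiv), toluene, 65 °C, dark
Reagents that add atoms: dimethyltitanocene Cp2TiMe2, [CH3-].[CH3-].[Ti+4].c1cc[cH-]c1.c1cc[cH-]c1
Why: Petasis methylenation turns lactones into exocyclic enol ethers without acid or base, C8 is now the only carbonyl group, and no stereocentre is touched.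

Step 11
Reactants: 21 {[(3R,5R)-5-bromo-3-[(1S,3S,4S)-3-bromo-4-chloro-4-methylcyclohexyl]-6,6-dimethyl-2-methylideneoxan-3-yl]oxy}triethylsilane
Product: 22 (3R,5R)-5-bromo-3-[(1S,3S,4S)-3-bromo-4-chloro-4-methylcyclohexyl]-6,6-dimethyl-2-methylideneoxan-3-ol (target)
Conditions: Bu4NF, THF, 0 °C; then H2O; chromatography on Et3N-deactivated silica
Reagents that add atoms: none
Why: Fluoride-induced desilylation cleaves the Si–O bond without acid, so the acid-labile enol ether should survive, and short contact at low temperature avoids E2 loss of HBr.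

Compound list
1 | prop-2-yn-1-ol | OCC#C | starting material
2 | (E)-1,3-dichlorobut-2-ene | ClC/C=C(\C)Cl | starting material
3 | (5E)-6-chlorohept-5-en-2-yn-1-ol | OCC#CC/C=C(\C)Cl | intermediate
4 | 1-bromo-3-methylbut-2-ene | BrCC=C(C)C | starting material
5 | [(2E,5E)-6-chloro-1-(chloromagnesiooxy)hepta-2,5-dien-2-yl]magnesium chloride | Cl[Mg]OC/C([Mg]Cl)=C\C/C=C(\C)Cl | intermediate
6 | (2Z,5E)-6-chloro-2-(3-methylbut-2-en-1-yl)hepta-2,5-dien-1-ol | OC/C(CC=C(C)C)=C\C/C=C(\C)Cl | intermediate
7 | [(2S,3R)-3-[(2E)-3-chlorobut-2-en-1-yl]-2-(3-methylbut-2-en-1-yl)oxiran-2-yl]methanol | OC[C@]1(CC=C(C)C)O[C@@H]1C/C=C(\C)Cl | intermediate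
8 | ethynyltrimethylsilane | C#C[Si](C)(C)C | starting material
9 | diethyl[(trimethylsilyl)ethynyl]aluminium | CC[Al](CC)C#C[Si](C)(C)C | intermediate
10 | (2R,3R,5E)-6-chloro-2-(3-methylbut-2-en-1-yl)-3-[(trimethylsilyl)ethynyl]hept-5-ene-1,2-diol | OC[C@@](O)(CC=C(C)C)[C@@H](C#C[Si](C)(C)C)C/C=C(\C)Cl | intermediate
11 | (2R,3R,5E)-6-chloro-2-hydroxy-2-(3-methylbut-2-en-1-yl)-3-[(trimethylsilyl)ethynyl]hept-5-enal | O=C[C@@](O)(CC=C(C)C)[C@@H](C#C[Si](C)(C)C)C/C=C(\C)Cl | intermediate
12 | (2R,3R,5E)-6-chloro-2-hydroxy-2-(3-methylbut-2-en-1-yl)-3-[(trimethylsilyl)ethynyl]hept-5-enoic acid | OC(=O)[C@@](O)(CC=C(C)C)[C@@H](C#C[Si](C)(C)C)C/C=C(\C)Cl | intermediate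
13 | triethylsilyl ester of 14 | CC[Si](CC)(CC)OC(=O)[C@@](O[Si](CC)(CC)CC)(CC=C(C)C)[C@@H](C#C[Si](C)(C)C)C/C=C(\C)Cl | intermediate
14 | (2R,3R,5E)-6-chloro-2-(3-methylbut-2-en-1-yl)-2-[(triethylsilyl)oxy]-3-[(trimethylsilyl)ethynyl]hept-5-enoic acid | OC(=O)[C@@](O[Si](CC)(CC)CC)(CC=C(C)C)[C@@H](C#C[Si](C)(C)C)C/C=C(\C)Cl | intermediate
15 | (3R,5R)-5-bromo-3-[(3R,5E)-6-chloro-1-(trimethylsilyl)hept-5-en-1-yn-3-yl]-6,6-dimethyl-3-[(triethylsilyl)oxy]oxan-2-one | O=C1OC(C)(C)[C@H](Br)C[C@@]1(O[Si](CC)(CC)CC)[C@@H](C#C[Si](C)(C)C)C/C=C(\C)Cl | intermediate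
16 | tricyclic dioxacarbenium ion (C8 bonded to O1 and to the oxygen on C2; C2=C3 bearing SiMe3 at C3; ring B closed) | CC1(C)[O+]=C2OC3=C([Si](C)(C)C)[C@](C)(Cl)[C@@H](Br)C[C@H]3[C@]2(O[Si](CC)(CC)CC)C[C@H]1Br | intermediate
17 | C3-trimethylsilyl derivative of 18 (C3 configuration not defined) | O=C1OC(C)(C)[C@H](Br)C[C@@]1(O[Si](CC)(CC)CC)[C@H]1C(=O)C([Si](C)(C)C)[C@](C)(Cl)[C@@H](Br)C1 | intermediate
18 | (3R,5R)-5-bromo-3-[(1S,4S,5S)-5-bromo-4-chloro-4-methyl-2-oxocyclohexyl]-6,6-dimethyl-3-[(triethylsilyl)oxy]oxan-2-one | O=C1OC(C)(C)[C@H](Br)C[C@@]1(O[Si](CC)(CC)CC)[C@H]1C(=O)C[C@](C)(Cl)[C@@H](Br)C1 | intermediate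
19 | p-toluenesulfonylhydrazone of 18 at C2 | O=C1OC(C)(C)[C@H](Br)C[C@@]1(O[Si](CC)(CC)CC)[C@H]1C(=NNS(=O)(=O)c2ccc(C)cc2)C[C@](C)(Cl)[C@@H](Br)C1 | intermediate
20 | (3R,5R)-5-bromo-3-[(1S,3S,4S)-3-bromo-4-chloro-4-methylcyclohexyl]-6,6-dimethyl-3-[(triethylsilyl)oxy]oxan-2-one | O=C1OC(C)(C)[C@H](Br)C[C@@]1(O[Si](CC)(CC)CC)[C@H]1CC[C@](C)(Cl)[C@@H](Br)C1 | intermediate
21 | {[(3R,5R)-5-bromo-3-[(1S,3S,4S)-3-bromo-4-chloro-4-methylcyclohexyl]-6,6-dimethyl-2-methylideneoxan-3-yl]oxy}triethylsilane | C=C1OC(C)(C)[C@H](Br)C[C@@]1(O[Si](CC)(CC)CC)[C@H]1CC[C@](C)(Cl)[C@@H](Br)C1 | intermediate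
22 | (3R,5R)-5-bromo-3-[(1S,3S,4S)-3-bromo-4-chloro-4-methylcyclohexyl]-6,6-dimethyl-2-methylideneoxan-3-ol | C=C1OC(C)(C)[C@H](Br)C[C@@]1(O)[C@H]1CC[C@](C)(Cl)[C@@H](Br)C1 | target

Total step count: 11. Longest linear sequence: 11 (from 1 or 2).

Steps most likely to fail

Step 8 (new method). Several processes could compete:
- ipso-bromodesilylation of the alkyne
- proton loss or halide capture of the bromonium ion before the C–C bond forms
- rotation in an open α-chloro cation, which would erode C4
- attack of the silyl ether oxygen on the bromonium ion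
- dealkylation of the dioxacarbenium ion at C12, or its hydrolysis towards the enol lactone

The fallback uses known chemistry and sets out from 15. NBS in buffered aqueous MeCN converts the chloroalkene into the α-bromo methyl ketone F1 (C5 epimers are separated). Hg(OTf)2-catalysed hydration of the silylalkyne with loss of silicon gives the bromo diketone F2. Soft enolisation with TiCl4/Bu3N closes the same ring by intramolecular aldol addition of the C3 methyl group to the C4 ketone and gives the tertiary alcohol F3. Dry HCl in CH2Cl2 exchanges the tertiary OH for Cl; the ionisation is bridged by the neighbouring bromine, so chloride enters anti to Br. The sequence rejoins the route at 18.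

Step 9. Hydrazone formation may be slow at the crowded C2 carbonyl. HCl may be lost by β-elimination from the β-chloro ketone or from its ene-hydrazine tautomer.

Step 7. Facial selectivity may be poor if the catalyst and the bias of the crowded C7 centre are mismatched, and 5-exo closure may compete. The fallback gives up reagent control and sets out from 14. Plain NBS bromolactonisation gives 15 together with the C11 epimer F4, and the two lactones are separated by chromatography. F4 is reopened reductively with Zn/AcOH to 14 and recycled. The route continues from 15.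

Further compounds
F1 | step 8 | (3R,5R)-5-bromo-3-[(3R,5S)-5-bromo-6-oxo-1-(trimethylsilyl)hept-1-yn-3-yl]-6,6-dimethyl-3-[(triethylsilyl)oxy]oxan-2-one | O=C1OC(C)(C)[C@H](Br)C[C@@]1(O[Si](CC)(CC)CC)[C@@H](C#C[Si](C)(C)C)C[C@H](Br)C(C)=O
F2 | step 8 | (3R,5R)-5-bromo-3-[(3S,5S)-5-bromo-2,6-dioxoheptan-3-yl]-6,6-dimethyl-3-[(triethylsilyl)oxy]oxan-2-one | O=C1OC(C)(C)[C@H](Br)C[C@@]1(O[Si](CC)(CC)CC)[C@@H](C(C)=O)C[C@H](Br)C(C)=O
F3 | step 8 | (3R,5R)-5-bromo-3-[(1S,5S)-5-bromo-4-hydroxy-4-methyl-2-oxocyclohexyl]-6,6-dimethyl-3-[(triethylsilyl)oxy]oxan-2-one (C4 epimers) | O=C1OC(C)(C)[C@H](Br)C[C@@]1(O[Si](CC)(CC)CC)[C@H]1C(=O)CC(C)(O)[C@@H](Br)C1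
F4 | step 7 | (3R,5S)-5-bromo-3-[(3R,5E)-6-chloro-1-(trimethylsilyl)hept-5-en-1-yn-3-yl]-6,6-dimethyl-3-[(triethylsilyl)oxy]oxan-2-one | O=C1OC(C)(C)[C@@H](Br)C[C@@]1(O[Si](CC)(CC)CC)[C@@H](C#C[Si](C)(C)C)C/C=C(\C)Cl
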